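**Plan**
- Retrosynthesis: the catechol silyl ethers, the enol methyl ether and the bridgehead aroyl group (C1–CO bond) are removed first. The remaining bicyclo[3.3.1]nonane-2,4,9-trione is cut at C5–C6, C1–C9 and C3–C4 into a lavandulyl malonate and an acyclic iodo ketone.
- Enabling feature: C5 is the common α-carbon of the C4 and C9 carbonyls (a hidden malonate carbon with two equivalent acyl arms), C9 is a ketone flanked by C1 and C5, and C1 and C3 are the two α-carbons of the C2 carbonyl.
- Forward: one pot joins the fragments (C5–C6, SN2), closes ring B (C5–C6–C7–C8–C1–C9) through C1–C9 and then ring A (C1–C2–C3–C4–C5–C9) through C3–C4.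
- End game: O-methylation, bridgehead lithiation and aroylation at C1, desilylation, demethylation.
- Stereochemistry: the lavandulyl centre and C7 come from two Evans alkylations ((S)- and (R)-4-benzyloxazolidin-2-one). C1 and C5 follow from C7 when the prochiral malonate is desymmetrised in the reversible first and chair-selective second Dieckmann closure; C1 is retained in the bridgehead acylation.

Key step: step 12

Remark: locants are those usual for this compound class (C1 aroyl bridgehead, C2–C4 enolised β-diketone, C5 lavandulyl bridgehead, C6 CH2, C7 prenyl CH, C8 CMe2, C9 bridging ketone). The enol is drawn as the 2-hydroxy-4-oxo tautomer of the target SMILES, and O-methylation is assumed to occur mainly at the less hindered O2.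

**Route**

Step 1
Reactants: 1 (S)-4-benzyloxazolidin-2-one; 2 3-methylbut-2-enoyl chloride
Product: 3 (S)-4-benzyl-3-(3-methylbut-2-enoyl)oxazolidin-2-one
Conditions: n-BuLi, THF, −78 °C; then 2, −78 to 0 °C
Reagents that add atoms: none
Why: N-acylation of the lithiated oxazolidinone by an acid chloride is the standard entry to Evans imides and creates no stereocentre.

Step 2
Reactants: 3; 4 1-bromo-3-methylbut-2-ene (prenyl bromide)
Product: 5 (S)-4-benzyl-3-[(2S)-5-methyl-2-(prop-1-en-2-yl)hex-4-enoyl]oxazolidin-2-one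
Conditions: NaN(SiMe3)2, THF, −78 °C; then 4, −78 to −40 °C
Reagents that add atoms: none
Why: γ-deprotonation should give the chelated (Z)-dienolate, which alkylates at the α-carbon on the face opposite the benzyl group (Evans deconjugative alkylation), setting the (S) lavandulyl centre and leaving the isopropenyl group.

Step 3
Reactants: 5
Product: 6 (S)-lavandulol [(2S)-5-methyl-2-(prop-1-en-2-yl)hex-4-en-1-ol]
Conditions: LiBH4, MeOH (1 equiv), Et2O, 0 °C
Reagents that add atoms: none
Why: reductive cleavage of the N-acyl oxazolidinone by LiBH4 should give the primary alcohol without epimerisation or alkene migration.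

Step 4
Reactants: 6
Product: 7 (S)-lavandulyl iodide [(5S)-5-(iodomethyl)-2,6-dimethylhepta-2,6-diene]
Conditions: I2, PPh3, imidazole, CH2Cl2, 0 °C to rt
Reagents that add atoms: iodine (II)
Why: Appel iodination replaces the primary hydroxyl by SN2 and does not touch the adjacent stereocentre.

Step 5
Reactants: 7; 8 dimethyl malonate
Product: 9 dimethyl 2-[(2R)-5-methyl-2-(prop-1-en-2-yl)hex-4-en-1-yl]malonate
Conditions: 8 (3 equiv), NaH, THF/DMF, 0 to 60 °C
Reagents that add atoms: none
Why: malonic ester alkylation with a primary iodide; the excess of malonate suppresses dialkylation, and the descriptor changes only through the priority order.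

Step 6
Reactants: 10 3,3-dimethylglutaric anhydride
Product: 11 5-methoxy-3,3-dimethyl-5-oxopentanoic acid
Conditions: MeOH, reflux
Reagents that add atoms: methanol (CO)
Why: alcoholysis of the symmetric cyclic anhydride gives the half ester and differentiates the two termini.

Step 7
Reactants: 11; 12 (R)-4-benzyloxazolidin-2-one
Product: 14 methyl 5-[(4R)-4-benzyl-2-oxooxazolidin-3-yl]-3,3-dimethyl-5-oxopentanoate, via mixed pivalic anhydride 13 (not isolated)
Conditions: t-BuCOCl, Et3N, THF, −20 °C; then 12, LiCl, rt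
Reagents that add atoms: none
Why: mixed-anhydride N-acylation of the oxazolidinone occurs at the less hindered carbonyl of the pivalic anhydride and leaves the methyl ester untouched.

Step 8
Reactants: 14; 4 1-bromo-3-methylbut-2-ene
Product: 15 methyl (4R)-5-[(4R)-4-benzyl-2-oxooxazolidin-3-yl]-3,3-dimethyl-4-(3-methylbut-2-en-1-yl)-5-oxopentanoate
Conditions: NaN(SiMe3)2, THF, −78 °C; then 4, −78 to −40 °C
Reagents that add atoms: none
Why: Evans alkylation, in which only the more acidic imide is enolised and the chelated (Z)-enolate takes up prenyl bromide opposite the benzyl group of the (R)-auxiliary, setting the centre that becomes C7.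

Step 9
Reactants: 15
Product: 17 (5R)-4,4-dimethyl-5-(3-methylbut-2-en-1-yl)oxan-2-one, via hydroxy ester 16 (not isolated)
Conditions: LiBH4 (1.1 equiv), MeOH, Et2O, 0 °C; then pyridinium p-toluenesulfonate (cat.), CH2Cl2, rt
Reagents that add atoms: none
Why: reductive cleavage of the imide gives the δ-hydroxy ester 16, which should lactonise readily under the gem-dimethyl effect; the stereocentre is not involved.

Step 10
Reactants: 17; 18 5-bromo-2-methylpent-2-ene
Product: 20 (9R)-9-(hydroxymethyl)-2,8,8,12-tetramethyltrideca-2,11-dien-6-one, via (4-methylpent-3-en-1-yl)lithium 19 (not isolated)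
Conditions: 18, Li (wire), Et2O, 0 °C; then 17, THF, −78 °C; then H2O
Reagents that add atoms: none
Why: mono-addition of an organolithium to a δ-lactone, in which the tetrahedral lithium hemiketal is stable at −78 °C and blocks a second addition; the product is expected as the hydroxy ketone in equilibrium with its lactol.

Step 11
Reactants: 20
Product: 21 (9R)-9-(iodomethyl)-2,8,8,12-tetramethyltrideca-2,11-dien-6-one
Conditions: I2, PPh3, imidazole, CH2Cl2, 0 °C to rt
Reagents that add atoms: iodine (II)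
Why: Appel iodination of the primary alcohol of the open-chain tautomer should drain the lactol equilibrium and leaves the ketone and C7 untouched.

Step 12
Reactants: 9; 21
Product: 24 (1S,5S,7S)-2-hydroxy-8,8-dimethyl-3,7-bis(3-methylbut-2-en-1-yl)-5-[(2R)-5-methyl-2-(prop-1-en-2-yl)hex-4-en-1-yl]bicyclo[3.3.1]non-2-ene-4,9-dione, via alkylated malonate 22 (not isolated), via ring B diketo ester 23 (not isolated)
Conditions: 9 (1.2 equiv), NaH (1.1 equiv), THF/DMPU, 0 °C; then 21, 60 °C; then KOt-Bu, t-BuOH, 60 °C; aq. HCl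
Reagents that add atoms: none
Why: The sodium salt of 9 displaces iodide at the primary carbon of 21 (SN2, C5–C6) to give 22, whose ketone a malonate anion does not enolise; KOt-Bu then forms the C1 enolate, which attacks one of the two ester groups on C5 (C1–C9, ring B, 6-(enolexo)-exo-trig Dieckmann) to give 23, and the C3 enolate of 23 attacks the remaining ester (C3–C4, ring A, 6-(enolendo)-exo-trig Dieckmann), ending in the stabilised C2–C3–C4 enolate of 24. The closest known reaction types are the malonic ester alkylation and the domino Dieckmann cyclisation of δ-keto malonates to bicyclo[3.3.1]nonane-2,4,9-triones. C5 stays prochiral until the first Dieckmann closure, which is reversible through the liberated methoxide, so both C5 epimers of 23 should interconvert. Only the epimer with the ester trans to the C7 prenyl group can hold the C1 acyl group and the C5 ester 1,3-diaxial on a chair of ring B with the prenyl group equatorial, so the C7 centre from step 8 fixes C1 and C5 and places the C7 prenyl group exo. The step needs C1 to close before C3 (six- against eight-membered ring) and no self-alkylation of 21 through C3, which the weakly basic preformed malonate anion secures.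

Step 13
Reactants: 24
Product: 25 (1S,5S,7S)-2-methoxy-8,8-dimethyl-3,7-bis(3-methylbut-2-en-1-yl)-5-[(2R)-5-methyl-2-(prop-1-en-2-yl)hex-4-en-1-yl]bicyclo[3.3.1]non-2-ene-4,9-dione
Conditions: Me2SO4, K2CO3, acetone, rt
Reagents that add atoms: dimethyl sulfate (COS(=O)(=O)OC)
Why: O-methylation of the enolised β-diketone with a hard electrophile should favour the less hindered O2 beside the C1–H bridgehead, and it removes the acidic enol proton before lithiation.

Step 14
Reactants: 26 3,4-dihydroxybenzoic acid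
Product: 28 3,4-bis(tert-butyldimethylsilyloxy)benzoic acid, via silyl ester 27 (not isolated)
Conditions: TBSCl (3.3 equiv), imidazole, DMF, rt; then AcOH/THF/H2O, rt
Reagents that add atoms: tert-butyldimethylsilyl chloride (CC(C)(C)[Si](C)(C)Cl)
Why: exhaustive silylation followed by mild hydrolysis, which cleaves the labile silyl ester 27 but not the aryl silyl ethers.

Step 15
Reactants: 28
Product: 29 3,4-bis(tert-butyldimethylsilyloxy)benzoyl chloride
Conditions: (COCl)2, DMF (cat.), CH2Cl2, 0 °C to rt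
Reagents that add atoms: oxalyl chloride (O=C(Cl)C(=O)Cl)
Why: Vilsmeier-type activation converts the acid into the acid chloride under conditions that aryl silyl ethers tolerate.

Step 16
Reactants: 25; 29
Product: 30 (1S,5R,7S)-1-[3,4-bis(tert-butyldimethylsilyloxy)benzoyl]-2-methoxy-8,8-dimethyl-3,7-bis(3-methylbut-2-en-1-yl)-5-[(2R)-5-methyl-2-(prop-1-en-2-yl)hex-4-en-1-yl]bicyclo[3.3.1]non-2-ene-4,9-dione
Conditions: lithium 2,2,6,6-tetramethylpiperidide, THF, −78 °C; then 29, −78 to −40 °C
Reagents that add atoms: none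
Why: bridgehead lithiation followed by C-acylation, where C1–H is the only acidic C–H left (C3 and C5 are fully substituted) and the pyramidal bridgehead carbanion, which cannot become a planar enolate in the cage, is acylated with retention.

Step 17
Reactants: 30
Product: 31 (1S,5R,7S)-1-(3,4-dihydroxybenzoyl)-2-methoxy-8,8-dimethyl-3,7-bis(3-methylbut-2-en-1-yl)-5-[(2R)-5-methyl-2-(prop-1-en-2-yl)hex-4-en-1-yl]bicyclo[3.3.1]non-2-ene-4,9-dione
Conditions: HF·pyridine, pyridine, THF, 0 °C
Reagents that add atoms: none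
Why: buffered fluoride cleavage of the two aryl silyl ethers avoids the acid that would cyclise prenyl groups and leaves the enol methyl ether in place.

Step 18
Reactants: 31
Product: 32 (1S,5R,7S)-1-(3,4-dihydroxybenzoyl)-2-hydroxy-8,8-dimethyl-3,7-bis(3-methylbut-2-en-1-yl)-5-[(2R)-5-methyl-2-(prop-1-en-2-yl)hex-4-en-1-yl]bicyclo[3.3.1]non-2-ene-4,9-dione
Conditions: LiCl, DMSO, 120 °C (degassed)
Reagents that add atoms: none
Why: Krapcho-type SN2 attack of chloride on the O-methyl group of the vinylogous ester should release the enolised β-diketone under neutral conditions that spare the alkenes and the catechol.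

**Compound list**
1 | (S)-4-benzyloxazolidin-2-one | O=C1N[C@@H](Cc2ccccc2)CO1 | starting material
2 | 3-methylbut-2-enoyl chloride | CC(C)=CC(=O)Cl | starting material
3 | (S)-4-benzyl-3-(3-methylbut-2-enoyl)oxazolidin-2-one | CC(C)=CC(=O)N1[C@@H](Cc2ccccc2)COC1=O | intermediate
4 | 1-bromo-3-methylbut-2-ene (prenyl bromide) | CC(C)=CCBr | starting material
5 | (S)-4-benzyl-3-[(2S)-5-methyl-2-(prop-1-en-2-yl)hex-4-enoyl]oxazolidin-2-one | C=C(C)[C@H](CC=C(C)C)C(=O)N1[C@@H](Cc2ccccc2)COC1=O | intermediate
6 | (S)-lavandulol, (2S)-5-methyl-2-(prop-1-en-2-yl)hex-4-en-1-ol | C=C(C)[C@H](CC=C(C)C)CO | intermediate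
7 | (S)-lavandulyl iodide, (5S)-5-(iodomethyl)-2,6-dimethylhepta-2,6-diene | C=C(C)[C@H](CC=C(C)C)CI | intermediate
8 | dimethyl malonate | COC(=O)CC(=O)OC | starting material
9 | dimethyl 2-[(2R)-5-methyl-2-(prop-1-en-2-yl)hex-4-en-1-yl]malonate | C=C(C)[C@H](CC=C(C)C)CC(C(=O)OC)C(=O)OC | intermediate
10 | 3,3-dimethylglutaric anhydride | CC1(C)CC(=O)OC(=O)C1 | starting material
11 | 5-methoxy-3,3-dimethyl-5-oxopentanoic acid | COC(=O)CC(C)(C)CC(=O)O | intermediate
12 | (R)-4-benzyloxazolidin-2-one | O=C1N[C@H](Cc2ccccc2)CO1 | starting material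
13 | mixed pivalic anhydride of 11 (formed in the flask) | COC(=O)CC(C)(C)CC(=O)OC(=O)C(C)(C)C | intermediate
14 | methyl 5-[(4R)-4-benzyl-2-oxooxazolidin-3-yl]-3,3-dimethyl-5-oxopentanoate | COC(=O)CC(C)(C)CC(=O)N1[C@H](Cc2ccccc2)COC1=O | intermediate
15 | methyl (4R)-5-[(4R)-4-benzyl-2-oxooxazolidin-3-yl]-3,3-dimethyl-4-(3-methylbut-2-en-1-yl)-5-oxopentanoate | COC(=O)CC(C)(C)[C@@H](CC=C(C)C)C(=O)N1[C@H](Cc2ccccc2)COC1=O | intermediate
16 | methyl (4R)-4-(hydroxymethyl)-3,3,7-trimethyloct-6-enoate (formed in the flask) | COC(=O)CC(C)(C)[C@@H](CC=C(C)C)CO | intermediate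
17 | (5R)-4,4-dimethyl-5-(3-methylbut-2-en-1-yl)oxan-2-one | O=C1CC(C)(C)[C@@H](CC=C(C)C)CO1 | intermediate
18 | 5-bromo-2-methylpent-2-ene | CC(C)=CCCBr | starting material
19 | (4-methylpent-3-en-1-yl)lithium (formed in the flask) | [Li]CCC=C(C)C | intermediate
20 | (9R)-9-(hydroxymethyl)-2,8,8,12-tetramethyltrideca-2,11-dien-6-one | CC(C)=CCCC(=O)CC(C)(C)[C@@H](CC=C(C)C)CO | intermediate
21 | (9R)-9-(iodomethyl)-2,8,8,12-tetramethyltrideca-2,11-dien-6-one | CC(C)=CCCC(=O)CC(C)(C)[C@@H](CC=C(C)C)CI | intermediate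
22 | dimethyl 2-[(2R)-5-methyl-2-(prop-1-en-2-yl)hex-4-en-1-yl]-2-[(2S)-3,3,9-trimethyl-2-(3-methylbut-2-en-1-yl)-5-oxodec-8-en-1-yl]malonate (formed in the flask) | C=C(C)[C@H](CC=C(C)C)CC(C(=O)OC)(C(=O)OC)C[C@H](CC=C(C)C)C(C)(C)CC(=O)CCC=C(C)C | intermediate
23 | methyl (1S,3S,5S)-4,4-dimethyl-5-(3-methylbut-2-en-1-yl)-3-(5-methylhex-4-enoyl)-1-[(2R)-5-methyl-2-(prop-1-en-2-yl)hex-4-en-1-yl]-2-oxocyclohexane-1-carboxylate (formed in the flask, productive epimer drawn) | C=C(C)[C@H](CC=C(C)C)C[C@]1(C(=O)OC)C[C@H](CC=C(C)C)C(C)(C)[C@H](C1=O)C(=O)CCC=C(C)C | intermediate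
24 | (1S,5S,7S)-2-hydroxy-8,8-dimethyl-3,7-bis(3-methylbut-2-en-1-yl)-5-[(2R)-5-methyl-2-(prop-1-en-2-yl)hex-4-en-1-yl]bicyclo[3.3.1]non-2-ene-4,9-dione | C=C(C)[C@H](CC=C(C)C)C[C@]12C[C@H](CC=C(C)C)C(C)(C)[C@H](C1=O)C(O)=C(CC=C(C)C)C2=O | intermediate
25 | (1S,5S,7S)-2-methoxy-8,8-dimethyl-3,7-bis(3-methylbut-2-en-1-yl)-5-[(2R)-5-methyl-2-(prop-1-en-2-yl)hex-4-en-1-yl]bicyclo[3.3.1]non-2-ene-4,9-dione | C=C(C)[C@H](CC=C(C)C)C[C@]12C[C@H](CC=C(C)C)C(C)(C)[C@H](C1=O)C(OC)=C(CC=C(C)C)C2=O | intermediate
26 | 3,4-dihydroxybenzoic acid | O=C(O)c1ccc(O)c(O)c1 | starting material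
27 | tert-butyldimethylsilyl 3,4-bis(tert-butyldimethylsilyloxy)benzoate (formed in the flask) | CC(C)(C)[Si](C)(C)OC(=O)c1ccc(O[Si](C)(C)C(C)(C)C)c(O[Si](C)(C)C(C)(C)C)c1 | intermediate
28 | 3,4-bis(tert-butyldimethylsilyloxy)benzoic acid | O=C(O)c1ccc(O[Si](C)(C)C(C)(C)C)c(O[Si](C)(C)C(C)(C)C)c1 | intermediate
29 | 3,4-bis(tert-butyldimethylsilyloxy)benzoyl chloride | O=C(Cl)c1ccc(O[Si](C)(C)C(C)(C)C)c(O[Si](C)(C)C(C)(C)C)c1 | intermediate
30 | (1S,5R,7S)-1-[3,4-bis(tert-butyldimethylsilyloxy)benzoyl]-2-methoxy-8,8-dimethyl-3,7-bis(3-methylbut-2-en-1-yl)-5-[(2R)-5-methyl-2-(prop-1-en-2-yl)hex-4-en-1-yl]bicyclo[3.3.1]non-2-ene-4,9-dione | C=C(C)[C@H](CC=C(C)C)C[C@]12C[C@H](CC=C(C)C)C(C)(C)[C@](C(=O)c3ccc(O[Si](C)(C)C(C)(C)C)c(O[Si](C)(C)C(C)(C)C)c3)(C1=O)C(OC)=C(CC=C(C)C)C2=O | intermediate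
31 | (1S,5R,7S)-1-(3,4-dihydroxybenzoyl)-2-methoxy-8,8-dimethyl-3,7-bis(3-methylbut-2-en-1-yl)-5-[(2R)-5-methyl-2-(prop-1-en-2-yl)hex-4-en-1-yl]bicyclo[3.3.1]non-2-ene-4,9-dione | C=C(C)[C@H](CC=C(C)C)C[C@]12C[C@H](CC=C(C)C)C(C)(C)[C@](C(=O)c3ccc(O)c(O)c3)(C1=O)C(OC)=C(CC=C(C)C)C2=O | intermediate
32 | (1S,5R,7S)-1-(3,4-dihydroxybenzoyl)-2-hydroxy-8,8-dimethyl-3,7-bis(3-methylbut-2-en-1-yl)-5-[(2R)-5-methyl-2-(prop-1-en-2-yl)hex-4-en-1-yl]bicyclo[3.3.1]non-2-ene-4,9-dione | C=C(C)[C@H](CC=C(C)C)C[C@]12C[C@H](CC=C(C)C)C(C)(C)[C@](C(=O)c3ccc(O)c(O)c3)(C1=O)C(O)=C(CC=C(C)C)C2=O | target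

**Count**
Total steps: 18. Longest linear sequence: 11 steps (steps 6–13 and 16–18).

**Steps most likely to fail**

Step 12. The displacement at the β-branched primary iodide by the tertiary malonate carbanion may be slower than elimination or than ring closure of the ketone through C3, so the cascade may never reach the Dieckmann stage. The fallback sets out from 21. It is first joined to unsubstituted dimethyl malonate 8 (NaH, THF/DMPU), whose secondary carbanion is far less hindered, to give dimethyl 2-[(2S)-3,3,9-trimethyl-2-(3-methylbut-2-en-1-yl)-5-oxodec-8-en-1-yl]malonate F1. F1 is then alkylated with the less encumbered iodide 7 (NaH, DMF, 60 °C) to give 22, now isolated, and 22 is closed separately with KOt-Bu in t-BuOH/THF at 60 °C through 23. The route is rejoined at 24.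

Step 16. The bridgehead carbanion beside the quaternary C8 may be captured too slowly by the bulky acid chloride, so that proton return or attack of the amide base on 29 takes over. The fallback sets out from 25. It is lithiated as before and trapped with the smaller and more reactive 3,4-bis(tert-butyldimethylsilyloxy)benzaldehyde F2 (from 3,4-dihydroxybenzaldehyde, TBSCl, imidazole). This gives the bridgehead carbinol F3 as a mixture at the carbinol centre, which is oxidised with Dess–Martin periodinane. The route is rejoined at 30.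

Step 9. Hydride may attack the ring carbonyl of the auxiliary (endocyclic cleavage), because the exocyclic carbonyl is flanked by a carbon that bears a prenyl and a tert-alkyl group, or it may go on to reduce the ester and the lactone. The fallback sets out from 15. Hydrolysis with LiOH and H2O2 (THF/H2O, 0 °C) gives (2R)-5-methoxy-3,3-dimethyl-2-(3-methylbut-2-en-1-yl)-5-oxopentanoic acid F4. F4 is converted with isobutyl chloroformate and N-methylmorpholine into the mixed carbonic anhydride F5, which NaBH4 reduces chemoselectively to 16. Lactonisation of 16 rejoins the route at 17.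

**Further compounds**
F1 | step 12 | dimethyl 2-[(2S)-3,3,9-trimethyl-2-(3-methylbut-2-en-1-yl)-5-oxodec-8-en-1-yl]malonate | COC(=O)C(C[C@H](CC=C(C)C)C(C)(C)CC(=O)CCC=C(C)C)C(=O)OC
F2 | step 16 | 3,4-bis(tert-butyldimethylsilyloxy)benzaldehyde | O=Cc1ccc(O[Si](C)(C)C(C)(C)C)c(O[Si](C)(C)C(C)(C)C)c1
F3 | step 16 | 1-{[3,4-bis(tert-butyldimethylsilyloxy)phenyl](hydroxy)methyl} analogue of 30 (ring and side-chain centres as in 30, carbinol centre undefined) | C=C(C)[C@H](CC=C(C)C)C[C@]12C[C@H](CC=C(C)C)C(C)(C)[C@](C(O)c3ccc(O[Si](C)(C)C(C)(C)C)c(O[Si](C)(C)C(C)(C)C)c3)(C1=O)C(OC)=C(CC=C(C)C)C2=O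
F4 | step 9 | (2R)-5-methoxy-3,3-dimethyl-2-(3-methylbut-2-en-1-yl)-5-oxopentanoic acid | COC(=O)CC(C)(C)[C@@H](CC=C(C)C)C(=O)O
F5 | step 9 | mixed isobutyl carbonic anhydride of F4 | COC(=O)CC(C)(C)[C@@H](CC=C(C)C)C(=O)OC(=O)OCC(C)C
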